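**Assumptions:** The amine catalyst in step 2 is chosen so that epoxide 5 forms as drawn. Acylation of lactol 16 is taken to give the axial (anomeric-effect) 1-isovalerate as the major, separable anomer.

## Retrosynthetic overview
1. Target ← HF·py removal of the C7 TBS group ← DDQ desaturation (C5–H/C6–H) of the dihydropyran acylal, which installs the C5=C6 diene.
2. The pyran ring (C4–C5 and O2–C1 bonds, lactol C1) ← amine-catalysed [3+3] oxa-annulation of a cyclopentene-carbaldehyde with malonaldehyde; C11 and C1 are then elaborated to CH2OAc and the acylal.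
3. Enal ← enol triflate/formylation of an α-hydroxy cyclopentanone ← Payne rearrangement/isovalerate opening of an epoxy-ketone.
4. Epoxy-ketone ← organocatalytic asymmetric epoxidation of 2-(hydroxymethyl)cyclopentenone, the Morita–Baylis–Hillman adduct of cyclopentenone and CH2O. The carbocycle comes from commercial cyclopentenone; the pyran is formed second (step 7).

## Route

**Step 1**
Reactants: 1 cyclopent-2-en-1-one; 2 formaldehyde
Product: 3 2-(hydroxymethyl)cyclopent-2-en-1-one
Conditions: 2 (37% aq.), imidazole (0.3 equiv), NaHCO3, THF/H2O, 23 °C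
Reagents that add atoms: formaldehyde, C=O
Why: Morita–Baylis–Hillman α-hydroxymethylation of the enone gives the achiral substrate for the asymmetric step.

**Step 2**
Reactants: 3; 4 hydrogen peroxide
Product: 5 (1S,5S)-1-(hydroxymethyl)-6-oxabicyclo[3.1.0]hexan-2-one
Conditions: 9-amino-9-deoxy-epi-quinidine·3TFA or 9-amino-9-deoxy-epi-quinine·3TFA (20 mol %, whichever leads to the 1S,5S epoxide), 4 (30% aq., 3 equiv), dioxane, 23 °C
Reagents that add atoms: hydrogen peroxide, OO
Why: Iminium-activated Weitz–Scheffer nucleophilic epoxidation delivers HOO⁻ to one enone face, which sets C7 and C8 (the first stereocentres) as a cis-epoxide with CH2OH on the opposite face.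

**Step 3**
Reactants: 5; 6 isovaleric acid
Product: 7 (2R,3S)-2,3-dihydroxy-2-{[(3-methylbutanoyl)oxy]methyl}cyclopentan-1-one
Conditions: 6 (3 equiv), Na2CO3 (1.5 equiv), H2O/MeCN 1:1, 60 °C
Reagents that add atoms: isovaleric acid, CC(C)CC(=O)O
Why: Payne rearrangement, in which the C10 alkoxide attacks C8 with inversion, forms the spiro-epoxide and leaves the C7 oxygen with retention; isovalerate then opens the primary C10 position by SN2. This gives trans C7-OH/C8-OH with C10 cis to C7-OH, as in the target.

**Step 4**
Reactants: 7; 8 TBSCl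
Product: 9 C7 TBS ether of 7
Conditions: 8 (1.1 equiv), imidazole, DMF, 0 °C
Reagents that add atoms: TBSCl, C[Si](C)(Cl)C(C)(C)C
Why: The secondary C7-OH is silylated selectively over the hindered tertiary C8-OH (silyl protection); no stereocentre changes.

**Step 5**
Reactants: 9; 10 N-phenylbis(trifluoromethanesulfonimide)
Product: 11 (4S,5R)-4-(TBSO)-5-hydroxy-5-(isovaleryloxymethyl)cyclopent-1-en-1-yl triflate
Conditions: KHMDS (2.2 equiv), THF, –78 °C; then 10
Reagents that add atoms: PhNTf2, O=S(=O)(N(c1ccccc1)S(=O)(=O)C(F)(F)F)C(F)(F)F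
Why: C8 is quaternary, so kinetic enolisation and O-triflation occur only toward C5, giving the C9=C5 enol triflate regiospecifically.

**Step 6**
Reactants: 11; 12 carbon monoxide; 13 Bu3SnH
Product: 14 (4S,5R)-4-(TBSO)-5-hydroxy-5-(isovaleryloxymethyl)cyclopent-1-ene-1-carbaldehyde
Conditions: Pd(PPh3)4 (5 mol %), LiCl, 13, 12 (1 atm), THF, 50 °C
Reagents that add atoms: carbon monoxide, [C-]#[O+]
Why: Pd-catalysed reductive carbonylation (Stille–Baillargeon formylation) of the vinyl triflate installs C1 as an enal CHO; the esters and silyl ether survive.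

**Step 7**
Reactants: 14; 15 malonaldehyde sodium salt
Product: 16 cis-fused cyclopenta[c]pyran lactol (C11 aldehyde; C1 anomeric mixture), SMILES below
Conditions: (R)-diphenylprolinol TMS ether (20 mol %), PhCO2H (40 mol %, liberates malonaldehyde from 15), CHCl3, 23 °C
Reagents that add atoms: malonaldehyde (free form), O=CCC=O
Why: Proposed new method: the secondary amine forms the iminium of the α,β-disubstituted cyclic enal, malonaldehyde enol adds at C5 from the lower face (the top face carries OTBS and CH2O-iVal), and the enol oxygen closes onto C1 to give the lactol. Cis ring fusion fixes C9-H up. The β-alkoxy-enal push–pull system (C3=C4–CHO) stabilises the lactol. The closest known reaction is the amine-catalysed Michael/hemiacetalisation of enals with 1,3-dicarbonyls to 2-hydroxy-3,4-dihydro-2H-pyrans.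

**Step 8**
Reactants: 16; 17 isovaleryl chloride
Product: 18 1-O-isovalerate (acylal) of 16, single anomer
Conditions: 17 (1.5 equiv), pyridine, DMAP (cat.), CH2Cl2, –20 → 0 °C
Reagents that add atoms: isovaleryl chloride, CC(C)CC(=O)Cl
Why: The lactol OH is acylated selectively over the tertiary alcohol; DMAP equilibration of the anomers favours the axial acylal (anomeric effect), which sets C1.

**Step 9**
Reactants: 18; 19 zinc borohydride
Product: 20 C11 primary alcohol of 18
Conditions: 19, Et2O, –20 °C
Reagents that add atoms: none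
Why: Zn(BH4)2 reduces the push–pull aldehyde in a 1,2-sense and leaves the acylal and esters untouched (chemoselective hydride reduction).

**Step 10**
Reactants: 20; 21 acetic anhydride
Product: 22 C11 acetate of 20
Conditions: 21, pyridine, DMAP (cat.), CH2Cl2, 0 °C
Reagents that add atoms: acetic anhydride, CC(=O)OC(C)=O
Why: Only the primary allylic alcohol is acetylated; the tertiary C8-OH is too hindered.

**Step 11**
Reactants: 22; 23 DDQ
Product: 24 C5=C6 diene (C7 TBS ether)
Conditions: 23 (1.3 equiv), 2,6-di-tert-butyl-4-methylpyridine (2 equiv), PhH, 50 °C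
Reagents that add atoms: none
Why: DDQ abstracts the doubly activated C5–H hydride to give the enol-ether-stabilised oxocarbenium ion, and E1 loss of C6–H forms the exocyclic C5=C6 alkene. C5 stereochemistry is deliberately destroyed; C9-H, C1, C7 and C8 are untouched.

**Step 12**
Reactants: 24; 25 HF·pyridine
Product: 26 target
Conditions: 25, pyridine, THF, 0 → 23 °C
Reagents that add atoms: none
Why: Buffered fluoride removes the C7 TBS ether under conditions the acylal and enol ether tolerate (silyl deprotection).

## Compound list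
1 | cyclopent-2-en-1-one | O=C1C=CCC1 | starting material
2 | formaldehyde | C=O | starting material
3 | 2-(hydroxymethyl)cyclopent-2-en-1-one | O=C1CCC=C1CO | intermediate
4 | hydrogen peroxide | OO | starting material
5 | (1S,5S)-1-(hydroxymethyl)-6-oxabicyclo[3.1.0]hexan-2-one | O=C1CC[C@@H]2O[C@]12CO | intermediate
6 | isovaleric acid | CC(C)CC(=O)O | starting material
7 | (2R,3S)-2,3-dihydroxy-2-(isovaleryloxymethyl)cyclopentan-1-one | O=C1CC[C@H](O)[C@]1(O)COC(=O)CC(C)C | intermediate
8 | tert-butyldimethylsilyl chloride | C[Si](C)(Cl)C(C)(C)C | starting material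
9 | C7 TBS ether of 7 | O=C1CC[C@H](O[Si](C)(C)C(C)(C)C)[C@]1(O)COC(=O)CC(C)C | intermediate
10 | N-phenylbis(triflimide) | O=S(=O)(N(c1ccccc1)S(=O)(=O)C(F)(F)F)C(F)(F)F | starting material
11 | enol triflate of 9 | FC(F)(F)S(=O)(=O)OC1=CC[C@H](O[Si](C)(C)C(C)(C)C)[C@]1(O)COC(=O)CC(C)C | intermediate
12 | carbon monoxide | [C-]#[O+] | starting material
13 | tributyltin hydride | CCCC[SnH](CCCC)CCCC | starting material
14 | enal (cyclopentene-1-carbaldehyde) | O=CC1=CC[C@H](O[Si](C)(C)C(C)(C)C)[C@]1(O)COC(=O)CC(C)C | intermediate
15 | malonaldehyde sodium salt | [Na+].[O-]C=CC=O | starting material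
16 | lactol, C11 aldehyde (C1 epimeric) | OC1OC=C(C=O)[C@H]2C[C@H](O[Si](C)(C)C(C)(C)C)[C@](O)(COC(=O)CC(C)C)[C@@H]12 | intermediate
17 | isovaleryl chloride | CC(C)CC(=O)Cl | starting material
18 | 1-O-isovalerate of 16 | O=CC1=CO[C@@H](OC(=O)CC(C)C)[C@H]2[C@@H]1C[C@H](O[Si](C)(C)C(C)(C)C)[C@]2(O)COC(=O)CC(C)C | intermediate
19 | zinc borohydride | [BH4-].[BH4-].[Zn+2] | starting material
20 | C11 alcohol from 18 | OCC1=CO[C@@H](OC(=O)CC(C)C)[C@H]2[C@@H]1C[C@H](O[Si](C)(C)C(C)(C)C)[C@]2(O)COC(=O)CC(C)C | intermediate
21 | acetic anhydride | CC(=O)OC(C)=O | starting material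
22 | C11 acetate of 20 | CC(=O)OCC1=CO[C@@H](OC(=O)CC(C)C)[C@H]2[C@@H]1C[C@H](O[Si](C)(C)C(C)(C)C)[C@]2(O)COC(=O)CC(C)C | intermediate
23 | DDQ | N#CC1=C(C#N)C(=O)C(Cl)=C(Cl)C1=O | starting material
24 | diene silyl ether | CC(=O)OCC1=CO[C@@H](OC(=O)CC(C)C)[C@H]2C1=C[C@H](O[Si](C)(C)C(C)(C)C)[C@]2(O)COC(=O)CC(C)C | intermediate
25 | HF·pyridine | F.c1ccncc1 | starting material
26 | target | CC(=O)OCC1=CO[C@@H](OC(=O)CC(C)C)[C@H]2C1=C[C@H](O)[C@]2(O)COC(=O)CC(C)C | target

## Totals
Total steps: 12. Longest linear sequence: 12.

## Three steps most likely to fail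
1. **Step 7, the proposed new [3+3] annulation.** The enal is α,β-disubstituted and hindered, so iminium formation may be slow and C9 elimination of the C8 oxygen is possible.
   - Fallback: a stepwise route. Sc(OTf)3-catalysed Mukaiyama–Michael addition of methyl 3-(trimethylsilyloxy)acrylate to 14, then acid lactolisation, then DIBAL reduction of the vinylogous carbonate (with the lactol TES-protected) before acylation.
2. **Step 11, DDQ desaturation.** It may give the endocyclic C5=C9 (2H-pyran) isomer instead of C5=C6.
   - Fallback: remove the TBS group, oxidise C7-OH to the ketone (DMP), and dehydrogenate with IBX·MPO to the push–pull dienone. Then reduce with Me4NBH(OAc)3, hydroxyl-directed from C8-OH, to give the trans C7/C8 diol.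
3. **Step 2, asymmetric epoxidation of the α-substituted cyclopentenone.** Enantioselectivity and conversion are uncertain for this substrate.
   - Fallback: Luche reduction of 3 to the allylic diol, titanium–tartrate (Sharpless) kinetic-resolution epoxidation, then DMP oxidation of the secondary alcohol to give 5.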